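## Retrosynthetic overview

1. Ambuic acid 14 comes from epoxyquinone 13 by a hydroxyl-directed reduction of the C4 ketone, which sets the last stereocentre cis to the oxirane.
2. 13 comes from iodo epoxy monoketal 9 by Suzuki–Miyaura coupling (C2–heptenyl) and unmasking; 9 comes from quinone monoketal 8 by tartrate-mediated asymmetric nucleophilic epoxidation (C5 and C6).
3. 8 comes from phenol 6 by one-pot ortho-iodination and oxidative dearomatization.
4. Key C6–CH2 bond: quinone monoketal 5 reacts as an α-keto cation (enolonium) equivalent with the γ-carbon of silyl dienolate 2, so two carbons that are both normally nucleophilic are joined and the whole side chain arrives in one step.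
5. Rings: the carbocycle is the benzene ring of 3, dearomatized in steps 3 and 5; the oxirane is the only ring formed (step 6).

Convention: C1 = ketone carbon, C2 = heptenyl-bearing carbon, C3 = CH2OH-bearing carbon, C4 = carbinol carbon, C5 = oxirane CH, C6 = quaternary oxirane carbon; the same locants are used for the aromatic precursors.

Assumption: diisopropyl L-tartrate is taken as the antipode that gives the (1R,6S)-epoxide 9; if the first run shows the opposite sense, the D-tartrate ester is used with no other change.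

## Route

Step 1
Reactants: 1 methyl (2E)-2-methylbut-2-enoate (methyl tiglate)
Product: 2 [(1-methoxy-2-methylbuta-1,3-dien-1-yl)oxy]trimethylsilane
Conditions: LiN(iPr)2 (commercial solution), THF/DMPU, −78 °C; Me3SiCl, −78 → 0 °C; distil
Reagents that add atoms: chlorotrimethylsilane (C[Si](C)(C)Cl)
Why: Kinetic γ-deprotonation of the enoate and O-silylation give the silyl dienolate (silyl ketene acetal formation); the E/Z mixture at the ketene acetal bond is irrelevant because that geometry is lost in step 4.

Step 2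
Reactants: 3 5-hydroxy-2-methoxybenzaldehyde
Product: 4 3-(hydroxymethyl)-4-methoxyphenol
Conditions: NaBH4, MeOH, 0 °C
Reagents that add atoms: none
Why: Borohydride reduction of the aryl aldehyde, done first because a free aldehyde would undergo Mukaiyama aldol addition in step 4.

Step 3
Reactants: 4 3-(hydroxymethyl)-4-methoxyphenol
Product: 5 3-(hydroxymethyl)-4,4-dimethoxycyclohexa-2,5-dien-1-one
Conditions: PhI(OAc)2, MeOH, 0 °C
Reagents that add atoms: methanol (CO)
Why: Oxidative dearomatization of a para-methoxyphenol, with methanol captured at the methoxy-bearing carbon C4, gives the quinone monoketal with C1 as the carbonyl.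

Step 4
Reactants: 5 3-(hydroxymethyl)-4,4-dimethoxycyclohexa-2,5-dien-1-one; 2 [(1-methoxy-2-methylbuta-1,3-dien-1-yl)oxy]trimethylsilane
Product: 6 methyl (2E)-4-[2-hydroxy-4-(hydroxymethyl)-5-methoxyphenyl]-2-methylbut-2-enoate
Conditions: 2 (2.5 equiv), Me3SiOTf (10 mol %), CH2Cl2, −78 °C; 1 M HCl/THF work-up
Reagents that add atoms: none
Why: Proposed new method: Me3SiOTf ionizes the allylic ketal (Noyori-type acetal activation) to a methoxy-stabilized dienone cation whose electrophilic termini are the carbons alpha to the C1 carbonyl; the silyl dienolate attacks through its γ-carbon at the less hindered of these (C6, remote from the CH2O-bearing C3) and tautomerization gives the phenol with the (E)-enoate, no stereocentre being formed; the closest known reactions are the acid-promoted SN2′-type α-substitution of quinone monoacetals by arenes and alkenes and the vinylogous Mukaiyama reaction of ester-derived silyl dienolates with oxocarbenium ions.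

Step 5
Reactants: 6 methyl (2E)-4-[2-hydroxy-4-(hydroxymethyl)-5-methoxyphenyl]-2-methylbut-2-enoate
Product: 8 methyl (2E)-4-[4-(hydroxymethyl)-5-iodo-3,3-dimethoxy-6-oxocyclohexa-1,4-dien-1-yl]-2-methylbut-2-enoate, via iodophenol 7 (not isolated)
Conditions: NIS (1.02 equiv), MeOH, −10 °C; then PhI(OAc)2 (1.1 equiv), 0 °C
Reagents that add atoms: N-iodosuccinimide (O=C1CCC(=O)N1I); methanol (CO)
Why: Electrophilic iodination goes ortho to the free phenol, where C2 is the only open position, and the same methanolic solution is then oxidatively dearomatized as in step 3; the enoate and the aryl iodide are inert to both reagents.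

Step 6
Reactants: 8 methyl (2E)-4-[4-(hydroxymethyl)-5-iodo-3,3-dimethoxy-6-oxocyclohexa-1,4-dien-1-yl]-2-methylbut-2-enoate
Product: 9 methyl (2E)-4-[(1R,6S)-4-(hydroxymethyl)-3-iodo-5,5-dimethoxy-2-oxo-7-oxabicyclo[4.1.0]hept-3-en-1-yl]-2-methylbut-2-enoate
Conditions: Ph3COOH, NaN(SiMe3)2, diisopropyl L-tartrate, 4 Å molecular sieves, toluene, −78 → −40 °C
Reagents that add atoms: triphenylmethyl hydroperoxide (OOC(c1ccccc1)(c1ccccc1)c1ccccc1)
Why: Hydroxyl-directed, tartrate-mediated asymmetric nucleophilic (Weitz–Scheffer-type) epoxidation: the peroxide adds to C5, the only unsubstituted enone β-carbon (C3 is fully substituted), and the enolate closes on oxygen, so C5 and C6 are set together with the absolute sense coming from the sodium tartrate–substrate alkoxide aggregate.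

Step 7
Reactants: 9 methyl (2E)-4-[(1R,6S)-4-(hydroxymethyl)-3-iodo-5,5-dimethoxy-2-oxo-7-oxabicyclo[4.1.0]hept-3-en-1-yl]-2-methylbut-2-enoate; 10 (1E)-hept-1-en-1-ylboronic acid
Product: 11 methyl (2E)-4-[(1R,6S)-3-[(1E)-hept-1-en-1-yl]-4-(hydroxymethyl)-5,5-dimethoxy-2-oxo-7-oxabicyclo[4.1.0]hept-3-en-1-yl]-2-methylbut-2-enoate
Conditions: Pd(PPh3)4 (5 mol %), K2CO3, degassed THF/H2O, 40 °C
Reagents that add atoms: none
Why: Suzuki–Miyaura coupling of an α-iodoenone with an (E)-alkenylboronic acid proceeds with retention of alkene geometry under mild carbonate conditions that leave the epoxy ketone, ketal and ester untouched.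

Step 8
Reactants: 11 methyl (2E)-4-[(1R,6S)-3-[(1E)-hept-1-en-1-yl]-4-(hydroxymethyl)-5,5-dimethoxy-2-oxo-7-oxabicyclo[4.1.0]hept-3-en-1-yl]-2-methylbut-2-enoate
Product: 13 (2E)-4-[(1R,6S)-3-[(1E)-hept-1-en-1-yl]-4-(hydroxymethyl)-2,5-dioxo-7-oxabicyclo[4.1.0]hept-3-en-1-yl]-2-methylbut-2-enoic acid, via ketal acid 12 (not isolated)
Conditions: LiOH, THF/H2O, 0 → 23 °C; then CF3CO2H/H2O added to the same flask, 0 → 23 °C
Reagents that add atoms: lithium hydroxide ([Li+].[OH-]); water (O)
Why: Ester saponification is run while C4 is still a ketal (no enolizable position, and the epoxy ketone has just survived basic peroxide), and acidification then hydrolyses the dimethyl ketal; α-keto epoxides are deactivated towards acid opening, so the stereocentres are untouched.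

Step 9
Reactants: 13 (2E)-4-[(1R,6S)-3-[(1E)-hept-1-en-1-yl]-4-(hydroxymethyl)-2,5-dioxo-7-oxabicyclo[4.1.0]hept-3-en-1-yl]-2-methylbut-2-enoic acid
Product: 14 ambuic acid, (2E)-4-[(1R,5R,6R)-3-[(1E)-hept-1-en-1-yl]-5-hydroxy-4-(hydroxymethyl)-2-oxo-7-oxabicyclo[4.1.0]hept-3-en-1-yl]-2-methylbut-2-enoic acid
Conditions: Me4NBH(OAc)3, MeCN/AcOH, −30 → 0 °C
Reagents that add atoms: none
Why: Hydroxyl-directed (Saksena–Evans-type) reduction: the primary hydroxyl exchanges onto boron and delivers hydride only to the adjacent C4 carbonyl (C1=O is out of reach and is not reduced by the free reagent), on the face anti to the neighbouring oxirane C–O bond, which gives the C4 alcohol cis to the epoxide (R at that centre).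

## Compound list

1 | methyl (2E)-2-methylbut-2-enoate (methyl tiglate) | C/C=C(\C)C(=O)OC | starting material
2 | [(1-methoxy-2-methylbuta-1,3-dien-1-yl)oxy]trimethylsilane (E/Z mixture at the ketene acetal bond) | COC(O[Si](C)(C)C)=C(C)C=C | intermediate
3 | 5-hydroxy-2-methoxybenzaldehyde | COc1ccc(O)cc1C=O | starting material
4 | 3-(hydroxymethyl)-4-methoxyphenol | COc1ccc(O)cc1CO | intermediate
5 | 3-(hydroxymethyl)-4,4-dimethoxycyclohexa-2,5-dien-1-one | O=C1C=C(CO)C(OC)(OC)C=C1 | intermediate
6 | methyl (2E)-4-[2-hydroxy-4-(hydroxymethyl)-5-methoxyphenyl]-2-methylbut-2-enoate | COc1cc(C/C=C(\C)C(=O)OC)c(O)cc1CO | intermediate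
7 | methyl (2E)-4-[2-hydroxy-4-(hydroxymethyl)-3-iodo-5-methoxyphenyl]-2-methylbut-2-enoate | COc1cc(C/C=C(\C)C(=O)OC)c(O)c(I)c1CO | intermediate
8 | methyl (2E)-4-[4-(hydroxymethyl)-5-iodo-3,3-dimethoxy-6-oxocyclohexa-1,4-dien-1-yl]-2-methylbut-2-enoate | O=C1C(I)=C(CO)C(OC)(OC)C=C1C/C=C(\C)C(=O)OC | intermediate
9 | methyl (2E)-4-[(1R,6S)-4-(hydroxymethyl)-3-iodo-5,5-dimethoxy-2-oxo-7-oxabicyclo[4.1.0]hept-3-en-1-yl]-2-methylbut-2-enoate | IC1=C(CO)C(OC)(OC)[C@H]2O[C@@]2(C/C=C(\C)C(=O)OC)C1=O | intermediate
10 | (1E)-hept-1-en-1-ylboronic acid | CCCCC/C=C/B(O)O | starting material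
11 | methyl (2E)-4-[(1R,6S)-3-[(1E)-hept-1-en-1-yl]-4-(hydroxymethyl)-5,5-dimethoxy-2-oxo-7-oxabicyclo[4.1.0]hept-3-en-1-yl]-2-methylbut-2-enoate | CCCCC/C=C/C1=C(CO)C(OC)(OC)[C@H]2O[C@@]2(C/C=C(\C)C(=O)OC)C1=O | intermediate
12 | (2E)-4-[(1R,6S)-3-[(1E)-hept-1-en-1-yl]-4-(hydroxymethyl)-5,5-dimethoxy-2-oxo-7-oxabicyclo[4.1.0]hept-3-en-1-yl]-2-methylbut-2-enoic acid | CCCCC/C=C/C1=C(CO)C(OC)(OC)[C@H]2O[C@@]2(C/C=C(\C)C(=O)O)C1=O | intermediate
13 | (2E)-4-[(1R,6S)-3-[(1E)-hept-1-en-1-yl]-4-(hydroxymethyl)-2,5-dioxo-7-oxabicyclo[4.1.0]hept-3-en-1-yl]-2-methylbut-2-enoic acid | CCCCC/C=C/C1=C(CO)C(=O)[C@H]2O[C@@]2(C/C=C(\C)C(=O)O)C1=O | intermediate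
14 | ambuic acid, (2E)-4-[(1R,5R,6R)-3-[(1E)-hept-1-en-1-yl]-5-hydroxy-4-(hydroxymethyl)-2-oxo-7-oxabicyclo[4.1.0]hept-3-en-1-yl]-2-methylbut-2-enoic acid | CCCCC/C=C/C1=C(CO)[C@@H](O)[C@H]2O[C@@]2(C/C=C(\C)C(=O)O)C1=O | target

## Step count and risks

Total steps: 9. Longest linear sequence: 8 (steps 2 to 9, from 3); step 1 is a one-step branch that feeds step 4.

**Step 4, the key coupling.** The ketal-derived cation can also be attacked at the ketal carbon, at C2, or in the Michael sense at C5, and the product phenol is itself a nucleophile. If the C6 adduct is not the major product, the fallback sets out from 4 and comes back at 6. Phenol 4 is brominated with N-bromosuccinimide and catalytic iPr2NH at the unhindered ortho position to give 2-bromo-5-(hydroxymethyl)-4-methoxyphenol F1. F1 is then joined to dienolate 2 by a palladium-catalysed γ-arylation (Pd(dba)2, P(tBu)3, ZnF2, DMF, 80 °C), which fixes the position of the side chain through the carbon–bromine bond instead of through cation regiochemistry.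

**Step 6, the asymmetric epoxidation.** The hydroxymethyl group of 8 sits next to the ketal, not next to the carbonyl as in the established hydroxyl-directed cases, so both the level and the sense of induction are untested. The fallback sets out from 7 (isolated after the N-iodosuccinimide stage of step 5) and comes back at 13. Oxidation of 7 with PhI(OAc)2 in CH2Cl2 in the presence of (2R,3R)-butane-2,3-diol, then catalytic BF3·OEt2, gives the butanediol spiroketal dienone F2. Epoxidation with tBuOOH and DBU gives two oxirane diastereomers that can be separated on silica, so the needed butanediol-ketal epoxide F3 is obtained as a single enantiomer whatever the ratio. Suzuki–Miyaura coupling with 10 as in step 7 gives the heptenyl butanediol-ketal epoxide F4. LiOH followed by a longer treatment with aqueous CF3CO2H removes the methyl ester and the dioxolane and gives 13.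

**Step 8, saponification and ketal hydrolysis.** The tiglate-type ester saponifies slowly, and epoxyquinone 13 carries a hydroxymethyl group next to a dienone, so it may close to a pyran by oxa-Michael addition in acid. The fallback sets out from 9 and comes back at 14, with the diene introduced last. LiOH and then aqueous CF3CO2H on 9 give the iodo epoxyquinone acid F5. Directed reduction with Me4NBH(OAc)3 as in step 9 gives the iodo epoxyquinol acid F6. Suzuki–Miyaura coupling of F6 with 10 (Pd(PPh3)4, K2CO3, aqueous THF, 23 °C) then gives 14 directly.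

## Further compounds

F1 | step 4 | 2-bromo-5-(hydroxymethyl)-4-methoxyphenol | COc1cc(Br)c(O)cc1CO
F2 | step 6 | butanediol spiroketal dienone: 8 with the two methoxy groups replaced by a (4R,5R)-4,5-dimethyl-1,3-dioxolane ring | O=C1C(I)=C(CO)C3(O[C@H](C)[C@@H](C)O3)C=C1C/C=C(\C)C(=O)OC
F3 | step 6 | butanediol-ketal epoxide: 9 with the two methoxy groups replaced by a (4R,5R)-4,5-dimethyl-1,3-dioxolane ring | IC1=C(CO)C3(O[C@H](C)[C@@H](C)O3)[C@H]2O[C@@]2(C/C=C(\C)C(=O)OC)C1=O
F4 | step 6 | heptenyl butanediol-ketal epoxide: 11 with the two methoxy groups replaced by a (4R,5R)-4,5-dimethyl-1,3-dioxolane ring | CCCCC/C=C/C1=C(CO)C3(O[C@H](C)[C@@H](C)O3)[C@H]2O[C@@]2(C/C=C(\C)C(=O)OC)C1=O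
F5 | step 8 | iodo epoxyquinone acid, (2E)-4-[(1R,6S)-4-(hydroxymethyl)-3-iodo-2,5-dioxo-7-oxabicyclo[4.1.0]hept-3-en-1-yl]-2-methylbut-2-enoic acid | IC1=C(CO)C(=O)[C@H]2O[C@@]2(C/C=C(\C)C(=O)O)C1=O
F6 | step 8 | iodo epoxyquinol acid, (2E)-4-[(1R,5R,6R)-5-hydroxy-4-(hydroxymethyl)-3-iodo-2-oxo-7-oxabicyclo[4.1.0]hept-3-en-1-yl]-2-methylbut-2-enoic acid | IC1=C(CO)[C@@H](O)[C@H]2O[C@@]2(C/C=C(\C)C(=O)O)C1=O
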